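**Reading the ends.** Without rate constants, the late amount of G can still be reckoned from the charges.

| flask | Q | Z | remark | time |
|---|---|---|---|---|
| oak | 0.070 M | 0.010 M | run made earlier |  |
| ash | 0.11 M | 0.010 M | run made earlier |  |
| birch | 0.050 M | 0.0050 M | run made earlier |  |
| flask | 0.050 M | 0.0100 M |  | 30 h |

| run | time / h | G / % | L / % | Q / % |
|---|---|---|---|---|
| oak | 1.50 | 13.0 | 13.3 | 13.1 |
| oak | 5.00 | 21.4 | 9.4 | 7.3 |
| oak | 8.00 | 25.8 | 4.6 | 4.2 |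
| oak | 12.0 | 29.3 | 2.4 | 2.4 |
| oak | 20.0 | 32.4 | 1.6 | 0.3 |
| oak | 25.0 | 33.0 | 0.7 | 0.5 |
| ash | 1.50 | 13.3 | 15.3 | 14.8 |
| ash | 5.00 | 22.7 | 9.3 | 8.3 |
| ash | 8.00 | 27.3 | 6.6 | 4.5 |
| ash | 12.0 | 30.2 | 2.9 | 3.4 |
| ash | 20.0 | 34.6 | 1.3 | 1.7 |
| ash | 25.0 | 35.2 | 1.1 | 0.6 |
| birch | 2.00 | 14.7 | 13.3 | 12.8 |
| birch | 6.00 | 24.7 | 7.8 | 6.9 |
| birch | 12.0 | 31.0 | 2.8 | 3.1 |
| birch | 15.0 | 33.5 | 0.8 | 2.5 |
| birch | 25.0 | 34.8 | 1.2 | 1.2 |

(readings scatter by 0.5 percentage points)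

1. ratio of G to L at 5.0 min
2. ratio of G to L at 1.5 h
3. ratio of G to L at 30 h



Suppose each Z takes one Q away from G. The share of Q spared is then one minus c_Z/c_Q, and the G reading late in a run, divided by that share, is a selectivity for G. At 25.0 h the oak, ash and birch runs give 38.5%, 38.7% and 38.7%, each G reading being good to 0.5 percentage points. Their mean is the spared yield, 38.6%.

**Birch beside flask.** Birch holds 0.050 M of Q, like this flask, yet this flask holds twice the Z. On this reckoning birch spares 90.0% of its Q, and its G reading at 25.0 h is 34.8%. This flask is reckoned to spare 80.0%, less than birch, so its late G comes to 30.9%, lower than the birch reading.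

**The forecast.** For the ratio of G to L it gives 0.4 at 5.0 min, 0.93 at 1.5 h and 90 at 30 h. It reads: “At 30 h, G≈33%”. That G differs from the reckoning above.

**The result.** The flask gives ratios of 0.544, 0.922 and 70.1 at those times. At 30 h this flask holds 17.8% of the Q charged as D, with G at 32.0% and L at 0.456%. The spared yield applied to the part not held as D gives 31.7% for G.

    Q ⇌ L (K = 2.76, k = 1.37 × 10⁻⁴ s⁻¹)
    Q ⇌ G (K = 95.5, k = 7.27 × 10⁻⁵ s⁻¹)
    Q ⇌ J (K = 1.86, k = 2.34 × 10⁻⁵ s⁻¹)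
    Q ⇌ E (K = 2.20, k = 4.25 × 10⁻⁴ s⁻¹)
    L → X (k = 1.12 × 10⁻⁴ s⁻¹)
    Q + Z → D (k = 0.00937 M⁻¹ s⁻¹)

**A second flask.** In the neighbour charged with 0.20 M of Q, the spared yield gives G as 36.7%. The computed G in that neighbour at 30 h is 36.8%, and its ratio of G to L at that time is 63.1.

(The data are calculated for substances that don't exist; noise was put on by code.)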